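Taking 10% of the two substrates together costs 25.0% of the charged coupling partner, and the protic impurity can claim another 12.5% of it, so 62.5% of the partner is the floor up to that moment.

left-handed substrate 0.0050 M; coupling partner 4.00 mM; protic impurity 0.500 mM; precatalyst 26 µM; right-handed substrate 0.0050 M

    coupling partner + catalyst + left-handed substrate → catalyst + left-handed product (k1 = 3.5 × 10⁶ /M²/s)
    coupling partner + catalyst + right-handed substrate → catalyst + right-handed product (k2 = 1.8 × 10⁶ /M²/s)
    precatalyst → catalyst (k3 = 0.31 /s)
    coupling partner + protic impurity → quenched reagent (k4 = 900 /M/s)

- the form that holds most of the catalyst when 10% of the left-handed substrate and right-handed substrate together are converted (catalyst / precatalyst)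
- its share of the catalyst then
- factor on the rate of making left-handed product when 10% of the left-handed substrate and right-handed substrate together are converted if precatalyst is charged twice over
- factor on the rate when 10% of the left-handed substrate and right-handed substrate together are converted if precatalyst is charged at 5.0 µM instead

I reckoned with one quantity, the working time: the seconds the whole catalyst charge, if active from the start, would need to reach that conversion. With the partner and substrates at midway amounts, the two substrates losing equally as if the catalyst told no hands, it came to 0.509 s. The charged amounts gave my lower bound, 0.363 s. The partner at its floor, with every converted molecule left-handed, gave my upper bound, 0.669 s.

Precatalyst turned into catalyst at 0.31 /s, so the work delivered by any moment was the elapsed time less the active fraction divided by that constant. The bounds put the precatalyst share between 48.6% and 59.8%. The working time gave 53.8% at 2.00 s, earlier than the precatalyst half-life of 2.24 s. So I committed to precatalyst as the larger part, though the low end of that share range stood under one half. At equal conversion I took the rate to follow the active catalyst, and halving the working time for the doubled charge gave me a factor of 1.50.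

The forecast named precatalyst at 53%, with a range of 48% to 58%, and rate factors of 1.5 for the doubled charge and 0.33 for the charge of 5.0 µM. Its centre lay inside my bracket, and its ground was that the conversion comes “before the precatalyst's roughly 2.2 s half-life”.

The flask as charged gave precatalyst at 53.6%, and the run with the doubled charge gave a factor of 1.50. At 2.00 s the partner in the flask as charged stood at 62.7% of its charge. From its active share, the work delivered by 2.01 s in that flask came to 0.515 s. For the flask charged with 5.0 µM precatalyst I stretched the working time to 2.65 s, and the same balance of work put 80.1% of its catalyst in the active form and its rate at 0.334 of the rate I had reckoned for the flask as charged; its run gave 0.334.

The constants were chosen freely; what happens was integrated by code.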